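**Plan**
- Retrosynthesis: the C17 ester is traced back to a CH2OSi group; the ring C11–C12 bond is then cut, because the C11 ketone and the adjacent C12 tertiary carbinol inside the 14-membered carbocycle form an α-hydroxy ketone, the retron of an aldehyde–ketone benzoin reaction.
- The open chain is cut at C5–C6 (allylic sulfone alkylation), at C3=C4 (Z-olefination) and back to the ring alkene of limonene (C3 and C12 by ozonolysis).
- Forward: a limonene-derived C12–C5 epoxy triflate and a geranyl-derived C6–C11 sulfone are joined at C5–C6, the sulfone is removed, both carbonyls are unmasked, and the only carbocycle (14-membered) closes last through C11–C12; C17 is then oxidised to the methyl ester.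
- Stereochemistry: C1 from (S)-limonene; C3/C4 from Sharpless epoxidation of a Z-allylic alcohol (Z from Still–Gennari olefination); 7E from the geranyl unit; C12 from the chiral carbene catalyst.

Key step: step 14

Remarks on the chemistry
- Target numbering is used throughout: C1 = ring CH bearing C15(=C16H2)–C17; C3/C4 oxirane (methyl on C4); C7=C8 (methyl on C8); C11 ketone; C12 carbinol (methyl on C12).
- The oxirane of the target carries C2 and C5 cis, so it must come from a (Z)-3,4-alkene.
- Assumption: the antipode of the aminoindanol-derived triazolium salt that gives the 12S ketol is found in a preliminary screen; both antipodes are accessible from the two enantiomers of cis-1-amino-2-indanol.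
- Compound 19 is carried as a mixture of C6 epimers, since C6 becomes a methylene group in step 12.
- Catalyst-bound species (Breslow intermediate, π-allylpalladium, titanium alkoxides) are treated as mechanism and are not numbered.

**Route**

Step 1
Reactants: 1 (S)-limonene
Product: 4 (S)-limonen-10-ol [2-[(1S)-4-methylcyclohex-3-en-1-yl]prop-2-en-1-ol], via 10-lithiolimonene 2 (not isolated), via dimethyl allylboronate 3 (not isolated)
Conditions: n-BuLi, TMEDA, hexane, rt; B(OMe)3, Et2O, −78 °C to rt; then 30% H2O2, aq NaOH, 0 °C to rt
Reagents that add atoms: n-butyllithium, [Li]CCCC (lithium of 2); trimethyl borate, COB(OC)OC (boron and methoxy groups of 3); hydrogen peroxide, OO (hydroxyl oxygen of 4)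
Why: Allylic lithiation of limonene with n-BuLi·TMEDA takes place at the isopropenyl methyl group, and borylation followed by oxidative C–B cleavage of the symmetrical 2-substituted allyl unit gives the primary allylic alcohol without regiochemical ambiguity while the ring stereocentre (later C1) is untouched.

Step 2
Reactants: 4 (S)-limonen-10-ol
Product: 5 tert-butyl({2-[(1S)-4-methylcyclohex-3-en-1-yl]prop-2-en-1-yl}oxy)diphenylsilane
Conditions: TBDPSCl, imidazole, DMF, rt
Reagents that add atoms: tert-butyl(chloro)diphenylsilane, CC(C)(C)[Si](Cl)(c1ccccc1)c1ccccc1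
Why: Standard silylation of a primary alcohol, the TBDPS ether being chosen because it must survive the acidic steps 5 and 13 and keeps C17 at the alcohol level so that no Michael acceptor is present in step 14.

Step 3
Reactants: 5 TBDPS ether of limonen-10-ol
Product: 6 (3S)-3-[3-(tert-butyldiphenylsilyloxy)prop-1-en-2-yl]-6-oxoheptanal
Conditions: O3 (1.0 equiv, Sudan Red 7B end point), pyridine, CH2Cl2, −78 °C
Reagents that add atoms: ozone, [O-][O+]=O
Why: Ozonolysis with pyridine as carbonyl-oxide scavenger cleaves the electron-rich trisubstituted ring alkene faster than the 1,1-disubstituted alkene, which is deactivated by its allylic silyloxy group, and releases the C3 aldehyde and the C12 methyl ketone in one operation with the C1 stereocentre (not α to either carbonyl) unaffected.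

Step 4
Reactants: 6 keto aldehyde; 7 ethyl 2-[bis(2,2,2-trifluoroethoxy)phosphoryl]propanoate
Product: 9 ethyl (2Z,5S)-5-[3-(tert-butyldiphenylsilyloxy)prop-1-en-2-yl]-2-methyl-8-oxonon-2-enoate, via potassium phosphonate carbanion 8 (not isolated)
Conditions: 7, KHMDS, 18-crown-6, THF, −78 °C; then 6, −78 °C
Reagents that add atoms: potassium bis(trimethylsilyl)amide, C[Si](C)(C)[N-][Si](C)(C)C.[K+] (potassium of 8)
Why: Still–Gennari olefination with the α-methyl bis(trifluoroethyl)phosphonate is kinetically Z-selective, so the ester carbon (C5) ends up cis to C2 as the cis-substituted oxirane requires, and the stabilised anion attacks only the aldehyde, leaving the methyl ketone untouched at −78 °C.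

Step 5
Reactants: 9 Z-enoate ketone
Product: 10 ethyl (2Z,5S)-5-[3-(tert-butyldiphenylsilyloxy)prop-1-en-2-yl]-2-methyl-7-(2-methyl-1,3-dioxolan-2-yl)hept-2-enoate
Conditions: TMSOCH2CH2OTMS, TMSOTf (cat.), CH2Cl2, −78 to −20 °C
Reagents that add atoms: 1,2-bis(trimethylsilyloxy)ethane, C[Si](C)(C)OCCO[Si](C)(C)C
Why: Noyori ketalisation under aprotic conditions masks the C12 ketone as a dioxolane that survives DIBAL-H, the sulfonyl carbanion and the hydride of step 12, while the conjugated ester and the silyl ether do not react.

Step 6
Reactants: 10 dioxolane ester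
Product: 11 (2Z,5S)-5-[3-(tert-butyldiphenylsilyloxy)prop-1-en-2-yl]-2-methyl-7-(2-methyl-1,3-dioxolan-2-yl)hept-2-en-1-ol
Conditions: DIBAL-H, CH2Cl2, −78 °C; Rochelle salt work-up
Reagents that add atoms: none
Why: DIBAL-H reduction of the enoate gives the allylic alcohol with retention of the Z geometry, ketal and silyl ether being inert.

Step 7
Reactants: 11 Z-allylic alcohol
Product: 12 [(2S,3R)-3-{(2S)-2-[3-(tert-butyldiphenylsilyloxy)prop-1-en-2-yl]-4-(2-methyl-1,3-dioxolan-2-yl)butyl}-2-methyloxiran-2-yl]methanol
Conditions: Ti(OiPr)4 (0.2 equiv), L-(+)-DET (0.24 equiv), t-BuOOH (anhydrous), 4 Å MS, CH2Cl2, −20 °C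
Reagents that add atoms: tert-butyl hydroperoxide, CC(C)(C)OO
Why: Sharpless asymmetric epoxidation is confined to the allylic-alcohol alkene, and L-(+)-diethyl tartrate delivers oxygen to the face that makes the carbinol-bearing oxirane carbon 2S (as in nerol to (2S,3R)-2,3-epoxynerol), which with syn addition to the Z alkene sets C4 as S and C3 as R under reagent control.

Step 8
Reactants: 12 epoxy alcohol
Product: 13 trifluoromethanesulfonate of epoxy alcohol 12
Conditions: Tf2O, 2,6-lutidine, CH2Cl2, −78 °C; used at once without chromatography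
Reagents that add atoms: trifluoromethanesulfonic anhydride, O=S(=O)(OS(=O)(=O)C(F)(F)F)C(F)(F)F
Why: Buffered low-temperature triflation of the primary epoxy alcohol gives an electrophile reactive enough for SN2 displacement at the hindered C5 while the adjacent oxirane stays intact.

Step 9
Reactants: 14 geranyl bromide
Product: 15 geranyl phenyl sulfone [(2E)-3,7-dimethylocta-2,6-dien-1-yl]sulfonylbenzene
Conditions: PhSO2Na, DMF, rt
Reagents that add atoms: sodium benzenesulfinate, [Na+].[O-]S(=O)c1ccccc1
Why: SN2 S-alkylation of benzenesulfinate by the primary allylic bromide gives the allylic sulfone with the 2E geometry (later 7E) retained.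

Step 10
Reactants: 15 geranyl phenyl sulfone
Product: 17 {[(2E)-6,6-dimethoxy-3-methylhex-2-en-1-yl]sulfonyl}benzene, via (4E)-4-methyl-6-(phenylsulfonyl)hex-4-enal 16 (not isolated)
Conditions: O3 (1.0 equiv, Sudan Red 7B end point), pyridine, CH2Cl2, −78 °C; evaporate; then HC(OMe)3, MeOH, p-TsOH (cat.), rt
Reagents that add atoms: ozone, [O-][O+]=O (carbonyl oxygen of 16); trimethyl orthoformate, COC(OC)OC (both methoxy groups of 17)
Why: Ozonolysis is selective for the remote isopropylidene alkene because the 2,3-alkene is deactivated by the allylic sulfonyl group, and acid-catalysed acetalisation of the crude aldehyde masks C11 against the carbanion and hydride chemistry that follows.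

Step 11
Reactants: 17 sulfone acetal; 13 epoxy triflate
Product: 19 C6-phenylsulfonyl seco bis-acetal (1S,3R,4S,7E; both C6 epimers), via lithiated sulfone 18 (not isolated)
Conditions: 17, n-BuLi, THF/DMPU, −78 °C; then 13, −78 °C; AcOH quench at −78 °C
Reagents that add atoms: n-butyllithium, [Li]CCCC (lithium of 18)
Why: Alkylation of a lithiated allylic sulfone, which reacts at the sulfonyl-bearing α-carbon without allylic transposition, with a primary triflate forms C5–C6, the triflate being displaced far faster than the trisubstituted oxirane is opened at −78 °C and the cold quench preventing 3-exo closure of the product anion onto the oxirane.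

Step 12
Reactants: 19 coupled sulfone
Product: 20 seco bis-acetal (C11 dimethyl acetal; C12 dioxolane; 1S,3R,4S,7E; C17 OTBDPS)
Conditions: PdCl2(dppp) (cat.), LiEt3BH, THF, −20 to 0 °C
Reagents that add atoms: none
Why: Palladium-catalysed reductive desulfonylation of an allylic sulfone (π-allylpalladium formation, then hydride transfer to the less substituted allyl terminus C6) restores the C6 methylene and keeps the trisubstituted 7E alkene in place, low temperature and short contact time being chosen so that hydride opening of the hindered oxirane does not compete.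

Step 13
Reactants: 20 seco bis-acetal
Product: 21 seco keto aldehyde (C11 aldehyde; C12 methyl ketone; 1S,3R,4S,7E; C17 OTBDPS)
Conditions: PPTS, acetone/H2O, rt to 40 °C
Reagents that add atoms: water, O
Why: Mild acid-catalysed acetal hydrolysis removes the dimethyl acetal and the ketone dioxolane together under conditions in which the trisubstituted oxirane and the TBDPS ether are expected to persist.

Step 14
Reactants: 21 seco keto aldehyde
Product: 22 macrocyclic ketol (1S,3R,4S,7E,12S)-1-[3-(tert-butyldiphenylsilyloxy)prop-1-en-2-yl]-3,4-epoxy-12-hydroxy-4,8,12-trimethylcyclotetradec-7-en-11-one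
Conditions: chiral aminoindanol-derived N-C6F5 triazolium tetrafluoroborate (20 mol%), DBU (15 mol%), toluene, 40 °C, Ar, syringe-pump addition of 21 to a final concentration of about 1 mM
Reagents that add atoms: none
Why: Proposed new method: the triazolylidene adds to the unhindered C11 aldehyde, proton transfer gives the Breslow intermediate (an acyl anion equivalent), this enaminol attacks the C12 methyl ketone, and proton shuttling with loss of the carbene releases the tertiary ketol; the closest known reaction is the NHC-catalysed intramolecular crossed aldehyde–ketone benzoin cyclisation, established for five- and six-membered rings but not for macrocycles. The 14-membered carbocycle closes in a 14-exo-trig mode (the ketone C=O lies outside the ring being formed) under pseudo-high dilution, so that intermolecular aldehyde homo-benzoin and aldol pathways are starved. The new C12 stereocentre is set by the catalyst, whose aminoindanol backbone shields one face of the Breslow intermediate and orients the ketone through the hydrogen bond from the enaminol OH; C1, C3 and C4 are too remote to bias the closure, so any 12R epimer is a diastereomer to be removed by chromatography. The crossed sense is inherent because only the aldehyde can form a Breslow intermediate and the ketone can only act as acceptor, and no Stetter acceptor is present because the acrylate is carried as its silyloxymethyl precursor. A weak, substoichiometric base and a stop at full conversion are meant to limit retro-benzoin erosion and α-ketol rearrangement.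

Step 15
Reactants: 22 macrocyclic ketol silyl ether
Product: 23 macrocyclic ketol with free C17 allylic alcohol
Conditions: TBAF, AcOH, THF, rt
Reagents that add atoms: none
Why: Fluoride-mediated desilylation buffered with acetic acid frees the C17 allylic alcohol without exposing the tertiary α-ketol to base (retro-benzoin or α-ketol rearrangement) or the oxirane to acid.

Step 16
Reactants: 23 allylic alcohol
Product: 24 macrocyclic enal (C17 aldehyde)
Conditions: Dess–Martin periodinane, NaHCO3, CH2Cl2, 0 °C to rt
Reagents that add atoms: none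
Why: Buffered Dess–Martin oxidation converts the primary allylic alcohol into the 2-substituted acrolein, while the tertiary alcohol cannot be oxidised and the oxirane sees no free acid.

Step 17
Reactants: 24 enal
Product: 25 macrocyclic acrylic acid (C17 acid)
Conditions: NaClO2, NaH2PO4, 2-methyl-2-butene, t-BuOH/H2O, 0 °C to rt
Reagents that add atoms: sodium chlorite, [Na+].[O-]Cl=O
Why: Pinnick oxidation converts the enal chemoselectively into the acrylic acid, with 2-methyl-2-butene scavenging hypochlorous acid to protect the 7,8-alkene and the phosphate buffer sparing the oxirane.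

Step 18
Reactants: 25 acrylic acid
Product: 26 target CNP0154954.4 methyl 2-[(1S,3R,4S,7E,12S)-3,4-epoxy-12-hydroxy-4,8,12-trimethyl-11-oxocyclotetradec-7-en-1-yl]prop-2-enoate
Conditions: TMSCHN2, toluene/MeOH, 0 °C
Reagents that add atoms: (trimethylsilyl)diazomethane, C[Si](C)(C)C=[N+]=[N-]
Why: Methyl esterification with (trimethylsilyl)diazomethane in methanol runs under neutral conditions that leave the tertiary alcohol, ketone, oxirane and acrylate untouched.

**Compound list**

1 | (S)-limonene | CC1=CC[C@H](CC1)C(C)=C | starting material
2 | 10-lithiolimonene | CC1=CC[C@H](CC1)C(=C)C[Li] | intermediate (not isolated)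
3 | dimethyl {2-[(1S)-4-methylcyclohex-3-en-1-yl]prop-2-en-1-yl}boronate | CC1=CC[C@H](CC1)C(=C)CB(OC)OC | intermediate (not isolated)
4 | (S)-limonen-10-ol | CC1=CC[C@H](CC1)C(=C)CO | intermediate
5 | TBDPS ether of 4 | CC1=CC[C@H](CC1)C(=C)CO[Si](c1ccccc1)(c1ccccc1)C(C)(C)C | intermediate
6 | (3S)-3-[3-(tert-butyldiphenylsilyloxy)prop-1-en-2-yl]-6-oxoheptanal | O=CC[C@@H](C(=C)CO[Si](c1ccccc1)(c1ccccc1)C(C)(C)C)CCC(C)=O | intermediate
7 | ethyl 2-[bis(2,2,2-trifluoroethoxy)phosphoryl]propanoate | CCOC(=O)C(C)P(=O)(OCC(F)(F)F)OCC(F)(F)F | starting material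
8 | potassium salt of the carbanion of 7 | CCOC(=O)[C-](C)P(=O)(OCC(F)(F)F)OCC(F)(F)F.[K+] | intermediate (not isolated)
9 | ethyl (2Z,5S)-5-[3-(tert-butyldiphenylsilyloxy)prop-1-en-2-yl]-2-methyl-8-oxonon-2-enoate | CCOC(=O)/C(C)=C\C[C@@H](C(=C)CO[Si](c1ccccc1)(c1ccccc1)C(C)(C)C)CCC(C)=O | intermediate
10 | ethyl (2Z,5S)-5-[3-(tert-butyldiphenylsilyloxy)prop-1-en-2-yl]-2-methyl-7-(2-methyl-1,3-dioxolan-2-yl)hept-2-enoate | CCOC(=O)/C(C)=C\C[C@@H](C(=C)CO[Si](c1ccccc1)(c1ccccc1)C(C)(C)C)CCC1(C)OCCO1 | intermediate
11 | (2Z,5S)-5-[3-(tert-butyldiphenylsilyloxy)prop-1-en-2-yl]-2-methyl-7-(2-methyl-1,3-dioxolan-2-yl)hept-2-en-1-ol | OC/C(C)=C\C[C@@H](C(=C)CO[Si](c1ccccc1)(c1ccccc1)C(C)(C)C)CCC1(C)OCCO1 | intermediate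
12 | [(2S,3R)-3-{(2S)-2-[3-(tert-butyldiphenylsilyloxy)prop-1-en-2-yl]-4-(2-methyl-1,3-dioxolan-2-yl)butyl}-2-methyloxiran-2-yl]methanol | OC[C@]1(C)O[C@@H]1C[C@@H](C(=C)CO[Si](c2ccccc2)(c2ccccc2)C(C)(C)C)CCC2(C)OCCO2 | intermediate
13 | trifluoromethanesulfonate of 12 | O=S(=O)(OC[C@]1(C)O[C@@H]1C[C@@H](C(=C)CO[Si](c2ccccc2)(c2ccccc2)C(C)(C)C)CCC2(C)OCCO2)C(F)(F)F | intermediate
14 | geranyl bromide, (2E)-1-bromo-3,7-dimethylocta-2,6-diene | CC(C)=CCC/C(C)=C/CBr | starting material
15 | geranyl phenyl sulfone | CC(C)=CCC/C(C)=C/CS(=O)(=O)c1ccccc1 | intermediate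
16 | (4E)-4-methyl-6-(phenylsulfonyl)hex-4-enal | O=CCC/C(C)=C/CS(=O)(=O)c1ccccc1 | intermediate (not isolated)
17 | {[(2E)-6,6-dimethoxy-3-methylhex-2-en-1-yl]sulfonyl}benzene | COC(OC)CC/C(C)=C/CS(=O)(=O)c1ccccc1 | intermediate
18 | α-lithio derivative of 17 | COC(OC)CC/C(C)=C/C([Li])S(=O)(=O)c1ccccc1 | intermediate (not isolated)
19 | C6-phenylsulfonyl seco bis-acetal (1S,3R,4S,7E; C6 epimer mixture; C11 dimethyl acetal; C12 dioxolane; C17 OTBDPS) | COC(OC)CC/C(C)=C/C(C[C@]1(C)O[C@@H]1C[C@@H](C(=C)CO[Si](c2ccccc2)(c2ccccc2)C(C)(C)C)CCC2(C)OCCO2)S(=O)(=O)c1ccccc1 | intermediate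
20 | seco bis-acetal (1S,3R,4S,7E; C11 dimethyl acetal; C12 dioxolane; C17 OTBDPS) | COC(OC)CC/C(C)=C/CC[C@]1(C)O[C@@H]1C[C@@H](C(=C)CO[Si](c2ccccc2)(c2ccccc2)C(C)(C)C)CCC2(C)OCCO2 | intermediate
21 | seco keto aldehyde (1S,3R,4S,7E; C11 aldehyde; C12 methyl ketone; C17 OTBDPS) | O=CCC/C(C)=C/CC[C@]1(C)O[C@@H]1C[C@@H](C(=C)CO[Si](c2ccccc2)(c2ccccc2)C(C)(C)C)CCC(C)=O | intermediate
22 | macrocyclic ketol, (1S,3R,4S,7E,12S)-1-[3-(tert-butyldiphenylsilyloxy)prop-1-en-2-yl]-3,4-epoxy-12-hydroxy-4,8,12-trimethylcyclotetradec-7-en-11-one | C=C(CO[Si](c3ccccc3)(c3ccccc3)C(C)(C)C)[C@H]1CC[C@](C)(O)C(=O)CC/C(C)=C/CC[C@]2(C)O[C@@H]2C1 | intermediate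
23 | macrocyclic ketol with C17 allylic alcohol | C=C(CO)[C@H]1CC[C@](C)(O)C(=O)CC/C(C)=C/CC[C@]2(C)O[C@@H]2C1 | intermediate
24 | macrocyclic enal (C17 aldehyde) | C=C(C=O)[C@H]1CC[C@](C)(O)C(=O)CC/C(C)=C/CC[C@]2(C)O[C@@H]2C1 | intermediate
25 | macrocyclic acrylic acid (C17 acid) | C=C(C(=O)O)[C@H]1CC[C@](C)(O)C(=O)CC/C(C)=C/CC[C@]2(C)O[C@@H]2C1 | intermediate
26 | CNP0154954.4, methyl 2-[(1S,3R,4S,7E,12S)-3,4-epoxy-12-hydroxy-4,8,12-trimethyl-11-oxocyclotetradec-7-en-1-yl]prop-2-enoate | C=C(C(=O)OC)[C@H]1CC[C@](C)(O)C(=O)CC/C(C)=C/CC[C@]2(C)O[C@@H]2C1 | target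

**Step count**
Total: 18 steps. Longest linear sequence: 16 steps (steps 1–8, then 11–18); the sulfone branch (steps 9–10) joins at step 11.

**Steps most likely to fail, with fallbacks**

1. Step 14 (Proposed new method). Ring closure through the Breslow intermediate may be too slow at the dilution required, so that aldehyde self-condensation, oligomerisation or reversal of the C11–C12 bond formation take over; the catalyst may also fail to control the C12 face. The fallback uses known chemistry, sets out from 21 and comes back at 22. Intramolecular pinacol coupling of keto aldehyde 21 with SmI2 in THF under high dilution would give the macrocyclic 11,12-diol F1. This is the reductive ketyl–carbonyl macrocyclisation classically run with low-valent titanium for 14-membered cembranoid rings; samarium(II) is taken here because it should tolerate the oxirane. The 12S isomers would be separated from the 12R isomers by chromatography. Parikh–Doering oxidation (SO3·pyridine, DMSO, i-Pr2NEt) of the secondary C11 hydroxyl, the tertiary one being inert, would then return ketol 22. The cost is that C12 is set without reagent control.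

2. Step 11. Displacement at the neopentyl-like C5 may be outrun by attack of the carbanion on the oxirane, by decomposition of the triflate, or by deprotonation of the product and 3-exo closure onto the oxirane. The fallback sets out from 11 and comes back at 19; it makes the C5–C6 bond before the oxirane exists, so steps 7 and 8 are not needed. Appel bromination (CBr4, PPh3, CH2Cl2, −20 °C) of allylic alcohol 11 would give the Z-allylic bromide F2. Alkylation of lithiated sulfone 18 with this reactive allylic bromide (the classical head-to-tail sulfone coupling) would give the triene sulfone F3. Shi epoxidation (fructose-derived ketone or its enantiomer, Oxone, pH 10.5 buffer, MeCN/dimethoxymethane, 0 °C) would then oxidise the 3,4-alkene to give 19. The 7,8-alkene is deactivated by the allylic sulfonyl group and the 1,1-disubstituted alkene by its allylic silyloxy group. The ketone enantiomer would be chosen by correlation with 19 from step 11, and the facial selectivity on a Z-trisubstituted alkene is the weak point of this variant.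

3. Step 12. Hydride opening of the oxirane may compete, or hydride may be delivered to the wrong allyl terminus with migration of the alkene or loss of the 7E geometry. The fallback sets out from 19 and comes back at 20 with no new compound (F0). It replaces the palladium–hydride pathway by electron-transfer cleavage of the C–S bond: 6% sodium amalgam, Na2HPO4, MeOH/THF, −20 °C (Julia-type reductive desulfonylation). This is a hydride-free method to which oxiranes, acetals and silyl ethers are inert; any alkene regioisomer would be removed by chromatography on silver nitrate-impregnated silica.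

**Further compounds**

F1 | step 14 | macrocyclic 11,12-diol (1S,3R,4S,7E,12S; C11 epimers; C17 OTBDPS) | C=C(CO[Si](c3ccccc3)(c3ccccc3)C(C)(C)C)[C@H]1CC[C@](C)(O)C(O)CC/C(C)=C/CC[C@]2(C)O[C@@H]2C1
F2 | step 11 | (2Z,5S)-1-bromo-5-[3-(tert-butyldiphenylsilyloxy)prop-1-en-2-yl]-2-methyl-7-(2-methyl-1,3-dioxolan-2-yl)hept-2-ene | BrC/C(C)=C\C[C@@H](C(=C)CO[Si](c1ccccc1)(c1ccccc1)C(C)(C)C)CCC1(C)OCCO1
F3 | step 11 | triene sulfone (1S,3Z,7E; C6 phenylsulfonyl, both epimers; C11 dimethyl acetal; C12 dioxolane; C17 OTBDPS) | COC(OC)CC/C(C)=C/C(C/C(C)=C\C[C@@H](C(=C)CO[Si](c2ccccc2)(c2ccccc2)C(C)(C)C)CCC2(C)OCCO2)S(=O)(=O)c1ccccc1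
F0 | step 12 | none | none
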